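**Plan**
The target, 2,4,7-tribromo-3-chloro-1H-indole, is cut first at C2–Br (back to a C2 carboxyl group), then at C3–Cl (back to C3–H) and at N–Ts, then at the pyrrole bond C2–C3, and last at N–CH2 and aryl C–N.
Enabling feature: C3 is attached to C3a and can begin as a formyl carbon on the benzene ring, while C2 can begin as the α-carbon of an N-aryl glycinate whose ester is later exchanged for bromine.
Forward: the benzene ring is bought with both bromines (future C4 and C7) in place; nitrogen enters by SNAr, the glycinate arm by N-alkylation, and the pyrrole ring (the only ring built) closes by C2–C3 aldol condensation.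
The end-game is detosylation, C3 chlorination, saponification and ipso-bromodecarboxylation at C2.
Stereochemistry: the target has none; the two transient stereocentres of the aldol adduct are erased on dehydration.

Key step: step 3

Assumption: Ts denotes p-toluenesulfonyl; aldol adduct 6 is expected as a racemic mixture of diastereomers and is drawn without configuration.

**Route**

Step 1
Reactants: 1 3,6-dibromo-2-fluorobenzaldehyde; 2 p-toluenesulfonamide
Product: 3 N-(3,6-dibromo-2-formylphenyl)-4-methylbenzenesulfonamide
Conditions: K2CO3, DMSO, 90 °C; then aq. HCl
Reagents that add atoms: none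
Why: Nucleophilic aromatic substitution (SNAr) in which the sulfonamide anion adds at the C–F carbon, activated by the ortho formyl group and the adjacent bromine, and fluoride should leave far faster than either bromide because addition is rate-limiting.

Step 2
Reactants: 3 N-(3,6-dibromo-2-formylphenyl)-4-methylbenzenesulfonamide; 4 ethyl bromoacetate
Product: 5 ethyl N-(3,6-dibromo-2-formylphenyl)-N-tosylglycinate
Conditions: K2CO3, acetone, rt → 40 °C
Reagents that add atoms: none
Why: SN2 N-alkylation of the acidic sulfonanilide N–H by a reactive α-bromo ester, under a mild heterogeneous base that should not enolise the glycinate appreciably, so that open-chain 5 can be isolated (any material that cyclises early converges in step 3).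

Step 3
Reactants: 5 ethyl N-(3,6-dibromo-2-formylphenyl)-N-tosylglycinate
Product: 7 ethyl 4,7-dibromo-1-tosyl-1H-indole-2-carboxylate, via 3-hydroxyindoline aldol adduct 6 (not isolated)
Conditions: K2CO3, 4 Å MS, DMF, 80 °C
Reagents that add atoms: none
Why: K2CO3 deprotonates the methylene flanked by the ester and the sulfonamide nitrogen, the ester enolate adds through carbon to the neighbouring formyl group to forge C2–C3 and give aldol adduct 6, and 6 then loses water by an E1cB pathway through the same ester enolate to aromatise to the indole. The closest known reaction type is the base-mediated cyclocondensation of N-sulfonyl-N-(2-formylaryl)glycinates to 1-sulfonylindole-2-carboxylates, an intramolecular aldol condensation. The pyrrole ring closes in a 5-exo-trig mode, the enolate carbon attacking the exocyclic C=O so that N1, C7a, C3a, C3 and C2 form the ring. No stereocentre survives, since the two created in 6 are both destroyed on dehydration and their relative configuration is irrelevant. The step needs a single site of enolisation and a single electrophile, which the substrate secures because the glycinate CH2 is the only acidic C–H, the aldehyde has no α-hydrogen and lies in a 1,5-relationship to the carbanion, and the bromines already fixed on the benzene ring can only end up at C4 and C7. Loss of water rather than of sulfinate from the C2 carbanion should be favoured by direct aromatisation, and the molecular sieves keep the liberated water from attacking the N–S bond or the ester.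

Step 4
Reactants: 7 ethyl 4,7-dibromo-1-tosyl-1H-indole-2-carboxylate
Product: 8 ethyl 4,7-dibromo-1H-indole-2-carboxylate
Conditions: Cs2CO3, THF/EtOH (2:1), rt
Reagents that add atoms: none
Why: Nucleophilic N-desulfonylation in which ethoxide attacks sulfur and expels an indolide that is stabilised by the C2 ester and relieved of peri strain against the C7 bromine, with ethanol chosen to match the ethyl ester.

Step 5
Reactants: 8 ethyl 4,7-dibromo-1H-indole-2-carboxylate
Product: 9 ethyl 4,7-dibromo-3-chloro-1H-indole-2-carboxylate
Conditions: NCS, DMF, rt → 50 °C
Reagents that add atoms: N-chlorosuccinimide, O=C1CCC(=O)N1Cl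
Why: Electrophilic aromatic chlorination at C3, the only free and the most nucleophilic position of the pyrrole ring, while C2 is blocked by the ester and the benzenoid positions are deactivated by the two bromines.

Step 6
Reactants: 9 ethyl 4,7-dibromo-3-chloro-1H-indole-2-carboxylate
Product: 10 4,7-dibromo-3-chloro-1H-indole-2-carboxylic acid
Conditions: LiOH·H2O, THF/EtOH/H2O, rt → 40 °C; then 1 M HCl
Reagents that add atoms: lithium hydroxide, [Li+].[OH-]
Why: Ester saponification by acyl substitution with hydroxide, under conditions to which the aryl and heteroaryl halides are inert, followed by acidification to the free acid.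

Step 7
Reactants: 10 4,7-dibromo-3-chloro-1H-indole-2-carboxylic acid
Product: 11 2,4,7-tribromo-3-chloro-1H-indole
Conditions: NBS, LiOAc (cat.), DMF, 0 °C → rt, dark
Reagents that add atoms: N-bromosuccinimide, O=C1CCC(=O)N1Br
Why: Halodecarboxylation (ipso-bromodecarboxylation, a Hunsdiecker-type substitution known for indole-2-carboxylic acids) in which electrophilic bromine attacks the carboxylate-bearing C2, C3 being blocked by chlorine, and the σ-complex rearomatises by losing CO2 instead of a proton.

**Compound list**
1 | 3,6-dibromo-2-fluorobenzaldehyde | O=Cc1c(F)c(Br)ccc1Br | starting material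
2 | p-toluenesulfonamide | Cc1ccc(S(N)(=O)=O)cc1 | starting material
3 | N-(3,6-dibromo-2-formylphenyl)-4-methylbenzenesulfonamide | Cc1ccc(cc1)S(=O)(=O)Nc1c(Br)ccc(Br)c1C=O | intermediate
4 | ethyl bromoacetate | CCOC(=O)CBr | starting material
5 | ethyl N-(3,6-dibromo-2-formylphenyl)-N-tosylglycinate | CCOC(=O)CN(c1c(Br)ccc(Br)c1C=O)S(=O)(=O)c1ccc(C)cc1 | intermediate
6 | ethyl 4,7-dibromo-3-hydroxy-1-tosylindoline-2-carboxylate (aldol adduct, racemic mixture of diastereomers, not isolated) | CCOC(=O)C1C(O)c2c(Br)ccc(Br)c2N1S(=O)(=O)c1ccc(C)cc1 | intermediate
7 | ethyl 4,7-dibromo-1-tosyl-1H-indole-2-carboxylate | CCOC(=O)c1cc2c(Br)ccc(Br)c2n1S(=O)(=O)c1ccc(C)cc1 | intermediate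
8 | ethyl 4,7-dibromo-1H-indole-2-carboxylate | CCOC(=O)c1cc2c(Br)ccc(Br)c2[nH]1 | intermediate
9 | ethyl 4,7-dibromo-3-chloro-1H-indole-2-carboxylate | CCOC(=O)c1[nH]c2c(Br)ccc(Br)c2c1Cl | intermediate
10 | 4,7-dibromo-3-chloro-1H-indole-2-carboxylic acid | OC(=O)c1[nH]c2c(Br)ccc(Br)c2c1Cl | intermediate
11 | 2,4,7-tribromo-3-chloro-1H-indole | Clc1c(Br)[nH]c2c(Br)ccc(Br)c12 | target

**Count and risks**
Total step count: 7. Longest linear sequence: 7 steps (1 → 11).

Steps most likely to fail:

1. Step 7. Bromine may attack the chlorine-bearing C3 instead of C2, which would lead to halogen migration or oxidative degradation of the pyrrole ring, or decarboxylation may lag behind bromination. The fallback sets out from 10 and returns at 11. Acid 10 is protodecarboxylated with Ag2CO3 (cat.) and AcOH (cat.) in DMSO at 120 °C to 4,7-dibromo-3-chloro-1H-indole F1. NBS in THF at 0 °C then brominates the only remaining pyrrole C–H, at C2, by ordinary electrophilic substitution of a 3-haloindole, giving 11.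

2. Step 3. Dehydration may stall at the aldol stage, or the enolate may expel sulfinate (N–S cleavage) in competition with loss of water. The fallback sets out from 5 and returns at 7. Compound 5 is cyclised under milder conditions (K2CO3, DMF, rt) so that the reaction stops at aldol adduct 6, which is isolated. The hydroxyl of 6 is activated with MsCl/Et3N in CH2Cl2 at 0 °C to give ethyl 4,7-dibromo-3-(methylsulfonyloxy)-1-tosylindoline-2-carboxylate F2. DBU then eliminates methanesulfonate across C2–C3, which makes β-elimination far easier than sulfinate loss and delivers 7.

3. Step 1. Fluoride displacement by the weakly nucleophilic, bulky sulfonamide anion at a doubly flanked carbon may be sluggish, and reversible condensation at the aldehyde may compete. The fallback sets out from 1 and returns at 3. The small, strongly nucleophilic azide ion (NaN3, DMSO, rt → 40 °C) displaces fluoride to give 2-azido-3,6-dibromobenzaldehyde F3. Staudinger reduction (PPh3, THF/H2O) gives 2-amino-3,6-dibromobenzaldehyde F4. Sulfonylation with TsCl in pyridine with DMAP (cat.) at 60 °C then furnishes 3.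

**Further compounds**
F1 | step 7 | 4,7-dibromo-3-chloro-1H-indole | Clc1c[nH]c2c(Br)ccc(Br)c12
F2 | step 3 | ethyl 4,7-dibromo-3-(methylsulfonyloxy)-1-tosylindoline-2-carboxylate | CCOC(=O)C1C(OS(C)(=O)=O)c2c(Br)ccc(Br)c2N1S(=O)(=O)c1ccc(C)cc1
F3 | step 1 | 2-azido-3,6-dibromobenzaldehyde | [N-]=[N+]=Nc1c(Br)ccc(Br)c1C=O
F4 | step 1 | 2-amino-3,6-dibromobenzaldehyde | Nc1c(Br)ccc(Br)c1C=O
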